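**Plan**
1. Retrosynthesis: cut the two ester C–O bonds (aroyl at O6, acetyl at O2) first. The 2α-OH is traced to a C2 ketone (reduction directed by the C4-OH), the C8=C9 alkene to a C9 ketone (enol triflate reduction), and H5/O6 to a C5=C6 alkene (hydroboration).
2. This leaves a hydroazulen-9-one in which C9(=O)–C10–C1 and the ring alkene C5=C6 form a γ,δ-unsaturated ketone with the quaternary C1 at the β-carbon. Cutting C1–C10 gives a 2-methylenetetrahydrofuran whose ring oxygen sits on C6 and whose C6 carries the cyclopentene (C5=C1).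
3. The enol ether comes from a γ-lactone; the C5–C6 bond is cut between a cyclopentenyllithium (from a 2-iodo-3-methyl-4-silyloxycyclopentenone) and β-methyl-γ-butyrolactone.
4. Forward: the five-membered ring is bought and decorated (C1 methyl, C5 iodide, C4 isopropyl carbinol), the chain is joined at C5–C6 and closed to the lactone, and the seven-membered carbocycle arises by Claisen ring expansion of the tetrahydrofuran.
5. Stereochemistry: C2 comes from the starting enone and is inverted late (oxidation, directed reduction); C4 by addition anti to the C2 silyloxy group; C6 (temporary) by CBS reduction, then transferred suprafacially to C1 in the rearrangement; H5 and O6 by α-face hydroboration anti to the C1 methyl.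

Key step: step 10

Remark: daucane numbering is used throughout (five-membered ring C1(CH3)–C2–C3–C4(isopropyl)–C5, seven-membered ring C1–C5–C6–C7–C8(CH3)–C9–C10; β = face of the C1 methyl). "R5" denotes the (3R,5R)-3-(tert-butyldimethylsilyloxy)-2-methyl-5-(propan-2-yl)-5-(triethylsilyloxy)cyclopent-1-en-1-yl group. Lactone 8 is assumed to be used as the racemate, so C8 is carried as a mixture of epimers (no stereo label at C8 in the SMILES of 10–14) until it becomes sp2 in step 11.

**Step 1**
Reactants: 1 (R)-4-(tert-butyldimethylsilyloxy)cyclopent-2-en-1-one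
Product: 2 tert-butyl(dimethyl){[(1R,2R)-2-methyl-4-(trimethylsilyloxy)cyclopent-3-en-1-yl]oxy}silane (methyl trans to OTBS)
Conditions: Me2CuLi (MeLi, CuI), TMSCl, THF, −78 °C; Et3N, aq. NaHCO3
Reagents that add atoms: methyllithium (as Me2CuLi) [Li]C; chlorotrimethylsilane C[Si](C)(C)Cl
Why: TMSCl-accelerated cuprate conjugate addition delivers methyl anti to the silyloxy group and traps the regiodefined enolate as its silyl enol ether before the silyloxy group can be eliminated; the new methine is erased in step 2.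

**Step 2**
Reactants: 2 silyl enol ether
Product: 3 (R)-4-(tert-butyldimethylsilyloxy)-3-methylcyclopent-2-en-1-one
Conditions: Pd(OAc)2 (1.05 equiv), MeCN, rt
Reagents that add atoms: none
Why: Saegusa–Ito oxidation (Pd(II) enolate, β-hydride elimination from the methyl-bearing carbon) restores the enone without touching the silyloxy stereocentre.

**Step 3**
Reactants: 3 methyl enone
Product: 4 (R)-4-(tert-butyldimethylsilyloxy)-2-iodo-3-methylcyclopent-2-en-1-one
Conditions: I2, pyridine/CH2Cl2 (1:1), 0 °C → rt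
Reagents that add atoms: iodine II
Why: Johnson α-iodination of an enone (pyridine addition, iodination, elimination) places iodine on the α-carbon, the future C5.

**Step 4**
Reactants: 4 iodoenone; 5 isopropylmagnesium chloride
Product: 6 (1R,4R)-4-(tert-butyldimethylsilyloxy)-2-iodo-3-methyl-1-(propan-2-yl)cyclopent-2-en-1-ol (OH cis to OTBS)
Conditions: 5, anhydrous CeCl3, THF, −78 °C; then 4; aq. NH4Cl
Reagents that add atoms: none
Why: Organocerium (Imamoto) 1,2-addition suppresses enolisation, β-hydride reduction and halogen–metal exchange, and the nucleophile should approach the carbonyl anti to the silyloxy group, so the tertiary OH ends cis to OTBS (C4, 4β-OH).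

**Step 5**
Reactants: 6 tertiary alcohol
Product: 7 (1R,4R)-4-(tert-butyldimethylsilyloxy)-2-iodo-3-methyl-1-(propan-2-yl)-1-(triethylsilyloxy)cyclopent-2-ene
Conditions: TESOTf, 2,6-lutidine, CH2Cl2, −78 → 0 °C
Reagents that add atoms: triethylsilyl trifluoromethanesulfonate CC[Si](CC)(CC)OS(=O)(=O)C(F)(F)F
Why: Silyl triflate silylation of a hindered tertiary alcohol; the TES ether protects the OH through the organolithium, titanium and thermal steps and later screens the β face.

**Step 6**
Reactants: 7 vinyl iodide; 8 rac-4-methyloxolan-2-one (β-methyl-γ-butyrolactone)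
Product: 10 4-hydroxy-3-methyl-1-R5-butan-1-one (C8 epimers), via cyclopentenyllithium 9 (not isolated)
Conditions: t-BuLi (2.1 equiv), Et2O, −78 °C; then 8, −78 → −40 °C; aq. NH4Cl
Reagents that add atoms: none
Why: Iodine–lithium exchange gives the vinyllithium, which opens the lactone by acyl substitution (C5–C6 bond); the lithium lactolate resists a second addition and collapses to the hydroxy enone on work-up.

**Step 7**
Reactants: 10 hydroxy enone
Product: 11 (1S)-3-methyl-1-R5-butane-1,4-diol (6S in daucane numbering; C8 epimers)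
Conditions: (R)-Me-CBS (0.3 equiv), catecholborane, toluene, −78 → −40 °C; MeOH, aq. NaOH
Reagents that add atoms: none
Why: Corey–Bakshi–Shibata reduction: with the α-branched cyclopentenyl group as the large and the CH2 chain as the small substituent, the (R)-oxazaborolidine is predicted to give the 6S carbinol under reagent control, the configuration needed for α-face bond formation in step 10.

**Step 8**
Reactants: 11 diol
Product: 12 (5S)-3-methyl-5-R5-oxolan-2-one (γ-lactone; O on C6, C9 carbonyl, C8 methyl)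
Conditions: TEMPO (cat.), PhI(OAc)2, CH2Cl2, rt
Reagents that add atoms: none
Why: TEMPO/PhI(OAc)2 oxidative lactonisation of a 1,4-diol: the primary alcohol is oxidised selectively, the hydroxy aldehyde closes to the lactol and this is oxidised on to the lactone, leaving the hindered C6 carbinol configuration intact.

**Step 9**
Reactants: 12 lactone
Product: 13 (2S)-4-methyl-5-methylidene-2-R5-oxolane (2-methylene-3-methyl-5-cyclopentenyltetrahydrofuran)
Conditions: Cp2TiMe2, toluene, 70 °C, dark; filtration through basic alumina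
Reagents that add atoms: dimethyltitanocene C[Ti](C)(C1C=CC=C1)C1C=CC=C1
Why: Petasis methylenation (thermally generated Cp2Ti=CH2, [2+2]/retro-[2+2] with the lactone carbonyl) gives the exocyclic enol ether under neutral conditions that the silyl ethers tolerate.

**Step 10**
Reactants: 13 methylene tetrahydrofuran
Product: 14 (1R,2R,4R)-2β-(tert-butyldimethylsilyloxy)-4β-(triethylsilyloxy)dauc-5-en-9-one (C8 epimers)
Conditions: o-xylene (degassed), Et3N (cat.), silylated sealed tube, 180–190 °C
Reagents that add atoms: none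
Why: Thermal [3,3]-sigmatropic (Claisen) rearrangement of the allyl vinyl ether C10=C9–O–C6–C5=C1: the C6–O bond breaks as C10 bonds to C1 and the enol ether becomes the C9 ketone. The closest known reaction is the Claisen ring expansion of 2-methylene-5-vinyltetrahydrofurans to cyclohept-4-enones. The seven-membered carbocycle closes by this pericyclic C1–C10 bond formation through the boat-like six-membered transition state imposed by the tetrahydrofuran ring (a two-atom ring enlargement, not an exo/endo cyclisation), which also makes the ring alkene C5=C6 cis. The new quaternary stereocentre C1 is controlled by C6: the shift is suprafacial on the allyl unit, so with 6S the oxygen leaves from, and C10 arrives on, the α face of the cyclopentene, anti to the C2 silyloxy group, giving 1R with the methyl β. The step needs the exocyclic enol ether to survive without isomerising into the ring and the crowded tetrasubstituted alkene to react; silylated glassware with a trace of amine should secure the first, and the weak allylic C6–O bond on an electron-rich alkene held next to the enol ether should secure the second.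

**Step 11**
Reactants: 14 ketone
Product: 15 (1R,2R,4R)-2β-(tert-butyldimethylsilyloxy)-4β-(triethylsilyloxy)-9-(trimethylsilyloxy)dauca-5,8-diene
Conditions: TMSCl, NaI, Et3N, MeCN, rt
Reagents that add atoms: chlorotrimethylsilane C[Si](C)(C)Cl
Why: Equilibrating silylation with TMSI made in situ should favour the thermodynamic, tetrasubstituted C8=C9 silyl enol ether over the less substituted C9=C10 isomer, and it removes the C8 stereocentre.

**Step 12**
Reactants: 15 silyl enol ether
Product: 17 (1R,2R,4R)-2β-(tert-butyldimethylsilyloxy)-4β-(triethylsilyloxy)dauca-5,8-dien-9-yl trifluoromethanesulfonate, via lithium enolate 16 (not isolated)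
Conditions: MeLi, THF, 0 °C; then PhNTf2, 0 °C → rt; aq. NH4Cl
Reagents that add atoms: N-phenylbis(trifluoromethanesulfonimide) O=S(=O)(N(c1ccccc1)S(=O)(=O)C(F)(F)F)C(F)(F)F
Why: MeLi cleaves the O–Si bond to the regiodefined lithium enolate without equilibration, and O-sulfonylation with PhNTf2 (McMurry–Scott enol triflate formation) fixes the double bond at C8=C9.

**Step 13**
Reactants: 17 enol triflate
Product: 19 (1R,2R,4R,5S,6S)-2β-(tert-butyldimethylsilyloxy)-6α-hydroxy-4β-(triethylsilyloxy)dauc-8-en-9-yl trifluoromethanesulfonate, via 6α-alkylborane 18 (not isolated)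
Conditions: BH3·THF, THF, 0 °C → rt; then NaBO3·4H2O, THF/H2O, rt
Reagents that add atoms: sodium perborate [Na+].[O-]OB=O
Why: Hydroboration–oxidation (syn, anti-Markovnikov): borane should add to the C5=C6 alkene with boron at C6 and hydrogen at C5 from the α face, opposite the C1 methyl and the C4 silyloxy group (as in Δ5-steroids), and oxidation with retention gives H5α and 6α-OH, while the tetrasubstituted, electron-poor enol triflate stays inert.

**Step 14**
Reactants: 19 hydroxy enol triflate
Product: 20 (1R,2R,4R,5S,6S)-2β-(tert-butyldimethylsilyloxy)-4β-(triethylsilyloxy)dauc-8-en-6α-ol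
Conditions: Pd(OAc)2 (cat.), PPh3, n-Bu3N, HCO2H, DMF, 60 °C
Reagents that add atoms: none
Why: Palladium-catalysed formate reduction of the enol triflate (oxidative addition, formate exchange, decarboxylation, reductive elimination) replaces OTf by H and leaves the alkene at C8=C9.

**Step 15**
Reactants: 20 alcohol; 21 4-acetoxybenzoyl chloride
Product: 22 (1R,2R,4R,5S,6S)-2β-(tert-butyldimethylsilyloxy)-4β-(triethylsilyloxy)dauc-8-en-6α-yl 4-acetoxybenzoate
Conditions: 21, Et3N, DMAP, CH2Cl2, 0 → 40 °C
Reagents that add atoms: none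
Why: DMAP-catalysed acylation of the only free hydroxyl (C6) by the acid chloride; the phenol travels as its acetate.

**Step 16**
Reactants: 22 bis-silyl ether
Product: 23 (1R,2R,4R,5S,6S)-2β,4β-dihydroxydauc-8-en-6α-yl 4-acetoxybenzoate
Conditions: HF·pyridine, pyridine, THF, 0 °C → rt
Reagents that add atoms: none
Why: Fluoride-mediated desilylation removes the TBS and TES ethers under buffered conditions that the esters and the trisubstituted alkene tolerate.

**Step 17**
Reactants: 23 diol
Product: 24 (1R,4R,5S,6S)-4β-hydroxy-2-oxodauc-8-en-6α-yl 4-acetoxybenzoate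
Conditions: Dess–Martin periodinane, NaHCO3, CH2Cl2, 0 °C
Reagents that add atoms: none
Why: Dess–Martin oxidation of the secondary C2 alcohol (the tertiary C4-OH cannot be oxidised) gives the β-hydroxy ketone, which is used at once to avoid dehydration.

**Step 18**
Reactants: 24 β-hydroxy ketone
Product: 25 (1R,2S,4R,5S,6S)-2α,4β-dihydroxydauc-8-en-6α-yl 4-acetoxybenzoate
Conditions: Me4NBH(OAc)3, MeCN/AcOH (1:1), −30 → 0 °C
Reagents that add atoms: none
Why: Evans–Saksena hydroxyl-directed reduction: the C4 β-hydroxyl binds boron and delivers hydride intramolecularly to the β face of the C2 ketone, giving the anti-1,3-diol, i.e. the 2α-alcohol (net inversion at C2).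

**Step 19**
Reactants: 25 diol
Product: 26 (1R,2S,4R,5S,6S)-2α-acetoxy-4β-hydroxydauc-8-en-6α-yl 4-acetoxybenzoate
Conditions: Ac2O, pyridine, DMAP (cat.), CH2Cl2, rt
Reagents that add atoms: acetic anhydride CC(=O)OC(C)=O
Why: DMAP-catalysed acetylation of the secondary C2-OH; the tertiary C4-OH should not react under these conditions.

**Step 20**
Reactants: 26 diacetate
Product: 27 (1R,2S,4R,5S,6S)-2α-acetoxy-4β-hydroxydauc-8-en-6α-yl 4-hydroxybenzoate (target)
Conditions: pyrrolidine, CH2Cl2, 0 °C
Reagents that add atoms: none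
Why: Chemoselective aminolysis of the aryl acetate (phenoxide is a far better leaving group than alkoxide) should leave the alkyl acetate and the hindered benzoate untouched.

**Compound list**
1 | (R)-4-(tert-butyldimethylsilyloxy)cyclopent-2-en-1-one | CC(C)(C)[Si](C)(C)O[C@@H]1CC(=O)C=C1 | starting material
2 | tert-butyl(dimethyl){[(1R,2R)-2-methyl-4-(trimethylsilyloxy)cyclopent-3-en-1-yl]oxy}silane | CC(C)(C)[Si](C)(C)O[C@@H]1CC(O[Si](C)(C)C)=C[C@H]1C | intermediate
3 | (R)-4-(tert-butyldimethylsilyloxy)-3-methylcyclopent-2-en-1-one | CC(C)(C)[Si](C)(C)O[C@@H]1CC(=O)C=C1C | intermediate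
4 | (R)-4-(tert-butyldimethylsilyloxy)-2-iodo-3-methylcyclopent-2-en-1-one | CC(C)(C)[Si](C)(C)O[C@@H]1CC(=O)C(I)=C1C | intermediate
5 | isopropylmagnesium chloride | CC(C)[Mg]Cl | starting material
6 | (1R,4R)-4-(tert-butyldimethylsilyloxy)-2-iodo-3-methyl-1-(propan-2-yl)cyclopent-2-en-1-ol | CC(C)(C)[Si](C)(C)O[C@@H]1C[C@@](O)(C(C)C)C(I)=C1C | intermediate
7 | (1R,4R)-4-(tert-butyldimethylsilyloxy)-2-iodo-3-methyl-1-(propan-2-yl)-1-(triethylsilyloxy)cyclopent-2-ene | CC(C)(C)[Si](C)(C)O[C@@H]1C[C@@](O[Si](CC)(CC)CC)(C(C)C)C(I)=C1C | intermediate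
8 | rac-4-methyloxolan-2-one (β-methyl-γ-butyrolactone) | CC1COC(=O)C1 | starting material
9 | [(3R,5R)-3-(tert-butyldimethylsilyloxy)-2-methyl-5-(propan-2-yl)-5-(triethylsilyloxy)cyclopent-1-en-1-yl]lithium | CC(C)(C)[Si](C)(C)O[C@@H]1C[C@@](O[Si](CC)(CC)CC)(C(C)C)C([Li])=C1C | intermediate (not isolated)
10 | 4-hydroxy-3-methyl-1-R5-butan-1-one (C8 epimers) | CC(C)(C)[Si](C)(C)O[C@@H]1C[C@@](O[Si](CC)(CC)CC)(C(C)C)C(C(=O)CC(C)CO)=C1C | intermediate
11 | (1S)-3-methyl-1-R5-butane-1,4-diol (C8 epimers) | CC(C)(C)[Si](C)(C)O[C@@H]1C[C@@](O[Si](CC)(CC)CC)(C(C)C)C([C@@H](O)CC(C)CO)=C1C | intermediate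
12 | (5S)-3-methyl-5-R5-oxolan-2-one (C8 epimers) | CC(C)(C)[Si](C)(C)O[C@@H]1C[C@@](O[Si](CC)(CC)CC)(C(C)C)C([C@@H]2CC(C)C(=O)O2)=C1C | intermediate
13 | (2S)-4-methyl-5-methylidene-2-R5-oxolane (C8 epimers) | CC(C)(C)[Si](C)(C)O[C@@H]1C[C@@](O[Si](CC)(CC)CC)(C(C)C)C([C@@H]2CC(C)C(=C)O2)=C1C | intermediate
14 | (1R,2R,4R)-2β-(tert-butyldimethylsilyloxy)-4β-(triethylsilyloxy)dauc-5-en-9-one (C8 epimers) | CC(C)(C)[Si](C)(C)O[C@@H]1C[C@@](O[Si](CC)(CC)CC)(C(C)C)C2=CCC(C)C(=O)C[C@@]12C | intermediate
15 | (1R,2R,4R)-2β-(tert-butyldimethylsilyloxy)-4β-(triethylsilyloxy)-9-(trimethylsilyloxy)dauca-5,8-diene | CC(C)(C)[Si](C)(C)O[C@@H]1C[C@@](O[Si](CC)(CC)CC)(C(C)C)C2=CCC(C)=C(O[Si](C)(C)C)C[C@@]12C | intermediate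
16 | lithium (1R,2R,4R)-2β-(tert-butyldimethylsilyloxy)-4β-(triethylsilyloxy)dauca-5,8-dien-9-olate | CC(C)(C)[Si](C)(C)O[C@@H]1C[C@@](O[Si](CC)(CC)CC)(C(C)C)C2=CCC(C)=C(O[Li])C[C@@]12C | intermediate (not isolated)
17 | (1R,2R,4R)-2β-(tert-butyldimethylsilyloxy)-4β-(triethylsilyloxy)dauca-5,8-dien-9-yl trifluoromethanesulfonate | CC(C)(C)[Si](C)(C)O[C@@H]1C[C@@](O[Si](CC)(CC)CC)(C(C)C)C2=CCC(C)=C(OS(=O)(=O)C(F)(F)F)C[C@@]12C | intermediate
18 | 6α-boryl adduct of 17 (drawn as the monoalkylborane; H5α) | CC(C)(C)[Si](C)(C)O[C@@H]1C[C@@](O[Si](CC)(CC)CC)(C(C)C)[C@@H]2[C@@H](B)CC(C)=C(OS(=O)(=O)C(F)(F)F)C[C@@]12C | intermediate (not isolated)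
19 | (1R,2R,4R,5S,6S)-2β-(tert-butyldimethylsilyloxy)-6α-hydroxy-4β-(triethylsilyloxy)dauc-8-en-9-yl trifluoromethanesulfonate | CC(C)(C)[Si](C)(C)O[C@@H]1C[C@@](O[Si](CC)(CC)CC)(C(C)C)[C@@H]2[C@@H](O)CC(C)=C(OS(=O)(=O)C(F)(F)F)C[C@@]12C | intermediate
20 | (1R,2R,4R,5S,6S)-2β-(tert-butyldimethylsilyloxy)-4β-(triethylsilyloxy)dauc-8-en-6α-ol | CC(C)(C)[Si](C)(C)O[C@@H]1C[C@@](O[Si](CC)(CC)CC)(C(C)C)[C@@H]2[C@@H](O)CC(C)=CC[C@@]12C | intermediate
21 | 4-acetoxybenzoyl chloride | CC(=O)Oc1ccc(cc1)C(Cl)=O | starting material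
22 | (1R,2R,4R,5S,6S)-2β-(tert-butyldimethylsilyloxy)-4β-(triethylsilyloxy)dauc-8-en-6α-yl 4-acetoxybenzoate | CC(C)(C)[Si](C)(C)O[C@@H]1C[C@@](O[Si](CC)(CC)CC)(C(C)C)[C@@H]2[C@@H](OC(=O)c3ccc(OC(C)=O)cc3)CC(C)=CC[C@@]12C | intermediate
23 | (1R,2R,4R,5S,6S)-2β,4β-dihydroxydauc-8-en-6α-yl 4-acetoxybenzoate | O[C@@H]1C[C@@](O)(C(C)C)[C@@H]2[C@@H](OC(=O)c3ccc(OC(C)=O)cc3)CC(C)=CC[C@@]12C | intermediate
24 | (1R,4R,5S,6S)-4β-hydroxy-2-oxodauc-8-en-6α-yl 4-acetoxybenzoate | O=C1C[C@@](O)(C(C)C)[C@@H]2[C@@H](OC(=O)c3ccc(OC(C)=O)cc3)CC(C)=CC[C@@]12C | intermediate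
25 | (1R,2S,4R,5S,6S)-2α,4β-dihydroxydauc-8-en-6α-yl 4-acetoxybenzoate | O[C@H]1C[C@@](O)(C(C)C)[C@@H]2[C@@H](OC(=O)c3ccc(OC(C)=O)cc3)CC(C)=CC[C@@]12C | intermediate
26 | (1R,2S,4R,5S,6S)-2α-acetoxy-4β-hydroxydauc-8-en-6α-yl 4-acetoxybenzoate | CC(=O)O[C@H]1C[C@@](O)(C(C)C)[C@@H]2[C@@H](OC(=O)c3ccc(OC(C)=O)cc3)CC(C)=CC[C@@]12C | intermediate
27 | (1R,2S,4R,5S,6S)-2α-acetoxy-4β-hydroxydauc-8-en-6α-yl 4-hydroxybenzoate | CC(=O)O[C@H]1C[C@@](O)(C(C)C)[C@@H]2[C@@H](OC(=O)c3ccc(O)cc3)CC(C)=CC[C@@]12C | target

**Totals**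
Total step count: 20. Longest linear sequence: 20 steps (1 → 27); 5, 8 and 21 are bought.

**Steps most likely to fail**

Step 10. In the reactive conformer C7 lies syn to the C1 methyl (allylic strain) and a quaternary centre is formed, so the rearrangement may need temperatures at which the exocyclic enol ether migrates into the ring or the allylic silyl ether is lost. The fallback sets out from 13 and uses the triisobutylaluminium-promoted Claisen rearrangement (i-Bu3Al, CH2Cl2, −78 °C → rt). Lewis-acid activation of the ether oxygen drives the same C1–C10 bond formation at low temperature, and the aluminium reagent reduces the new ketone in the same flask, giving the (1R,2R,4R)-2β-(tert-butyldimethylsilyloxy)-4β-(triethylsilyloxy)dauc-5-en-9-ol F1. Dess–Martin oxidation of F1 returns to the route at 14.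

Step 7. The oxazaborolidine may discriminate poorly between the faces of a twisted enone flanked by a quaternary carbon and a methyl-bearing alkene carbon, or uncatalysed reduction through the free primary hydroxyl may compete. Either would give the 6R epimer, which cannot put its oxygen on the α face in step 10. The fallback sets out from 7 and sets C6 by allylboration of an aldehyde instead of ketone reduction. Iodine–lithium exchange (t-BuLi) and DMF give the (3R,5R)-3-(tert-butyldimethylsilyloxy)-2-methyl-5-(propan-2-yl)-5-(triethylsilyloxy)cyclopent-1-ene-1-carbaldehyde F2. Brown allylboration with (−)-Ipc2B(2-methylallyl) (from (−)-Ipc2BOMe and 2-methylallylmagnesium chloride; oxidative work-up) is expected to give the (1S)-3-methyl-1-R5-but-3-en-1-ol F3. Hydroboration of its 1,1-disubstituted alkene with 9-BBN followed by NaOH/H2O2 returns to the route at diol 11.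

Step 13. Borane may add slowly to an alkene whose C5 is flanked by two quaternary carbons, so that the forcing conditions and the oxidative work-up destroy the enol triflate before C6 is oxygenated. The fallback sets out from 15 and masks the ketone as an enol phosphate instead. MeLi followed by ClP(O)(OEt)2 traps enolate 16 as the (1R,2R,4R)-2β-(tert-butyldimethylsilyloxy)-4β-(triethylsilyloxy)dauca-5,8-dien-9-yl diethyl phosphate F4. This should tolerate BH3·SMe2 at 40–50 °C and NaOH/H2O2, giving the (1R,2R,4R,5S,6S)-6α-hydroxy-2β-(tert-butyldimethylsilyloxy)-4β-(triethylsilyloxy)dauc-8-en-9-yl diethyl phosphate F5. Dissolving-metal cleavage of the enol phosphate (Li, EtNH2, t-BuOH, THF, −78 → 0 °C) returns to the route at 20.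

**Further compounds**
F1 | step 10 | (1R,2R,4R)-2β-(tert-butyldimethylsilyloxy)-4β-(triethylsilyloxy)dauc-5-en-9-ol (C8 and C9 epimers) | CC(C)(C)[Si](C)(C)O[C@@H]1C[C@@](O[Si](CC)(CC)CC)(C(C)C)C2=CCC(C)C(O)C[C@@]12C
F2 | step 7 | (3R,5R)-3-(tert-butyldimethylsilyloxy)-2-methyl-5-(propan-2-yl)-5-(triethylsilyloxy)cyclopent-1-ene-1-carbaldehyde | CC(C)(C)[Si](C)(C)O[C@@H]1C[C@@](O[Si](CC)(CC)CC)(C(C)C)C(C=O)=C1C
F3 | step 7 | (1S)-3-methyl-1-R5-but-3-en-1-ol | CC(C)(C)[Si](C)(C)O[C@@H]1C[C@@](O[Si](CC)(CC)CC)(C(C)C)C([C@@H](O)CC(C)=C)=C1C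
F4 | step 13 | (1R,2R,4R)-2β-(tert-butyldimethylsilyloxy)-4β-(triethylsilyloxy)dauca-5,8-dien-9-yl diethyl phosphate | CC(C)(C)[Si](C)(C)O[C@@H]1C[C@@](O[Si](CC)(CC)CC)(C(C)C)C2=CCC(C)=C(OP(=O)(OCC)OCC)C[C@@]12C
F5 | step 13 | (1R,2R,4R,5S,6S)-6α-hydroxy-2β-(tert-butyldimethylsilyloxy)-4β-(triethylsilyloxy)dauc-8-en-9-yl diethyl phosphate | CC(C)(C)[Si](C)(C)O[C@@H]1C[C@@](O[Si](CC)(CC)CC)(C(C)C)[C@@H]2[C@@H](O)CC(C)=C(OP(=O)(OCC)OCC)C[C@@]12C
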